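**Retrosynthetic overview**
1. Target ⇒ (S)-configured dearomatised dienone (a 6-methyl-2,6-diprenyl acylphloroglucinol) by one oxidative radical bicyclisation with hydroxylative termination (cuts: ring-carbon–CH bond, CMe2–CH bond, C–OH bond).
2. (S)-Dienone ⇒ achiral deoxycohumulone + MeI by enantioselective desymmetrising dearomative C-methylation under chiral phase-transfer organocatalysis (first stereocentre; it controls both bridgeheads and the ring-fusion CH).
3. Deoxycohumulone ⇒ phlorisobutyrophenone + two prenyl bromide ⇒ phloroglucinol + isobutyryl chloride.
4. Ring order: ring A (six-membered, the purchased arene, dearomatised in the methylation) → ring B (cyclopentanone of the bicyclo[3.2.1]octane, first 5-exo closure) → ring C (cyclopentane, second 5-exo closure).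

Assumption: enolised β-triketones are written in the tautomer of the target SMILES; CIP descriptors refer to that tautomer.

**Step 1**
Reactants: 1 phloroglucinol (benzene-1,3,5-triol); 2 isobutyryl chloride (2-methylpropanoyl chloride)
Product: 3 phlorisobutyrophenone (2-methyl-1-(2,4,6-trihydroxyphenyl)propan-1-one)
Conditions: AlCl3 (3.5 equiv), PhNO2/CH2Cl2, 0 °C to 23 °C, 16 h; then ice/1 M HCl
Reagents that add atoms: isobutyryl chloride (compound 2), CC(C)C(=O)Cl
Why: Friedel–Crafts C-acylation of the threefold symmetric, very electron-rich arene; the aryl ketone formed is deactivated and chelated to aluminium, so the reaction stops at monoacylation; no stereocentre is formed.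

**Step 2**
Reactants: 3 phlorisobutyrophenone; 4 prenyl bromide (1-bromo-3-methylbut-2-ene)
Product: 6 deoxycohumulone (2-methyl-1-[2,4,6-trihydroxy-3,5-bis(3-methylbut-2-en-1-yl)phenyl]propan-1-one), via mono-prenyl ketone 5 (not isolated)
Conditions: 4 (2.1 equiv), 2 M aq KOH (3 equiv), 0 °C, 2 h; then 1 M HCl to pH 2, chromatography
Reagents that add atoms: prenyl bromide (compound 4), CC(C)=CCBr
Why: twofold C-alkylation of the ambident phenoxide by SN2 at the primary allylic bromide; water hydrogen-bonds the phenoxide oxygens and so favours attack through the two free ring carbons; no stereocentre is formed.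

**Step 3**
Reactants: 6 deoxycohumulone; 7 iodomethane
Product: 8 (6S)-3,5-dihydroxy-6-methyl-2,6-bis(3-methylbut-2-en-1-yl)-4-(2-methylpropanoyl)cyclohexa-2,4-dien-1-one
Conditions: 7 (1.05 equiv, slow addition), 2,7-bis[(O(9)-allylhydrocinchonidinium-1-yl)methyl]naphthalene dibromide (10 mol%), CsOH·H2O (2.2 equiv), 4 Å molecular sieves, toluene/CH2Cl2 (2:1), −40 °C, 24 h; then 1 M citric acid
Reagents that add atoms: iodomethane (compound 7), CI
Why: Proposed new method: desymmetrising dearomative C-methylation under chiral phase-transfer catalysis, in which the chiral bis-ammonium cation forms a tight contact ion pair with the phenoxide of 6 (the two ortho hydroxyls stay hydrogen-bonded to the acyl group), covers one of the two homotopic prenylated ring carbons and one ring face with its quinoline and naphthalene walls, and leaves the other carbon to attack MeI from the open face, which creates the methyl/prenyl quaternary centre of 8 in the (S) configuration (the pseudo-enantiomeric hydrocinchoninium dimer is used instead if the first run shows the opposite sense); the closest known reaction types are the cinchona phase-transfer alkylative dearomatisation–annulation of 3,5-diprenyl acylphloroglucinols with enal electrophiles and the phase-transfer asymmetric α-methylation of glycine imine enolates, whereas C-methylation of 6 itself is known only in racemic form (NaOMe, MeI).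

**Step 4**
Reactants: 8 (6S)-dienone
Product: 13 (1S,3S,5S,7S)-8-hydroxy-3-(2-hydroxypropan-2-yl)-4,4,7-trimethyl-9-(2-methylpropanoyl)tricyclo[5.3.1.0^1,5]undec-8-ene-10,11-dione (the target), via ring-carbon radical 9 (not isolated), via bicyclic tertiary radical 10 (not isolated), via tricyclic tertiary radical 11 (not isolated), via tricyclic tertiary cation 12 (not isolated)
Conditions: Mn(OAc)3·2H2O (2.5 equiv), degassed AcOH/H2O (9:1), Ar, 23 °C, 3 h; aqueous work-up, NaHCO3 extraction, preparative HPLC
Reagents that add atoms: water, O
Why: manganese triacetate oxidative radical bicyclisation with radical–polar crossover (the reaction type used for the racemic isopropenyl congeners): one-electron oxidation of the enol gives 9, which closes 5-exo onto the prenyl group of the quaternary carbon on the only face that group can reach (this fixes bridgehead C1 relative to C7, and only the adduct with the radical carbon exo, syn to the bridging ketone, can close again, which fixes C5); 10 then closes 5-exo onto the bridgehead prenyl group to give 11, trivalent manganese oxidises 11 to 12 and water adds; this second closure has little facial bias at C3 (about 1:1 expected), the cation of the unwanted C3 epimer sits next to the enol oxygen and is largely diverted to a neutral cyclic enol ether, and 13 is isolated as a single diastereomer from the acidic fraction by HPLC.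

**Compound list**
1 | phloroglucinol (benzene-1,3,5-triol) | Oc1cc(O)cc(O)c1 | starting material
2 | isobutyryl chloride (2-methylpropanoyl chloride) | CC(C)C(=O)Cl | starting material
3 | phlorisobutyrophenone, 2-methyl-1-(2,4,6-trihydroxyphenyl)propan-1-one | CC(C)C(=O)c1c(O)cc(O)cc1O | intermediate
4 | prenyl bromide (1-bromo-3-methylbut-2-ene) | CC(C)=CCBr | starting material
5 | mono-prenyl ketone, 2-methyl-1-[2,4,6-trihydroxy-3-(3-methylbut-2-en-1-yl)phenyl]propan-1-one (not isolated) | CC(C)C(=O)c1c(O)cc(O)c(CC=C(C)C)c1O | intermediate
6 | deoxycohumulone, 2-methyl-1-[2,4,6-trihydroxy-3,5-bis(3-methylbut-2-en-1-yl)phenyl]propan-1-one (achiral) | CC(C)C(=O)c1c(O)c(CC=C(C)C)c(O)c(CC=C(C)C)c1O | intermediate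
7 | iodomethane | CI | starting material
8 | (6S)-3,5-dihydroxy-6-methyl-2,6-bis(3-methylbut-2-en-1-yl)-4-(2-methylpropanoyl)cyclohexa-2,4-dien-1-one | CC(C)C(=O)C1=C(O)[C@](C)(CC=C(C)C)C(=O)C(CC=C(C)C)=C1O | intermediate
9 | ring-carbon radical: 8 after loss of the enol hydrogen atom, spin drawn at C2 (the prenylated ring carbon), C6 still (S) (not isolated) | CC(C)C(=O)C1=C(O)[C@](C)(CC=C(C)C)C(=O)[C](CC=C(C)C)C1=O | intermediate
10 | bicyclic tertiary radical: 2-[2-hydroxy-1-methyl-5-(3-methylbut-2-en-1-yl)-3-(2-methylpropanoyl)-4,8-dioxobicyclo[3.2.1]oct-2-en-6-yl]propan-2-yl, side chain exo (syn to the bridging ketone), bridgeheads as in 13 (not isolated) | CC(C)C(=O)C1=C(O)[C@]2(C)C[C@@H]([C](C)C)[C@](CC=C(C)C)(C1=O)C2=O | intermediate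
11 | tricyclic tertiary radical: 13 with the tertiary OH replaced by an unpaired electron, all four ring stereocentres as in 13 (not isolated) | CC(C)C(=O)C1=C(O)[C@]2(C)C[C@H]3C(C)(C)[C@@H]([C](C)C)C[C@@]3(C1=O)C2=O | intermediate
12 | tricyclic tertiary cation: the propan-2-ylium ion from 11, stereocentres as in 13 (not isolated) | CC(C)C(=O)C1=C(O)[C@]2(C)C[C@H]3C(C)(C)[C@@H]([C+](C)C)C[C@@]3(C1=O)C2=O | intermediate
13 | (1S,3S,5S,7S)-8-hydroxy-3-(2-hydroxypropan-2-yl)-4,4,7-trimethyl-9-(2-methylpropanoyl)tricyclo[5.3.1.0^1,5]undec-8-ene-10,11-dione; the hydroxypropyl group is cis to the bridging ketone and to the CH2 of the two-carbon bridge | CC(C)C(=O)C1=C(O)[C@]2(C)C[C@H]3C(C)(C)[C@@H](C(C)(C)O)C[C@@]3(C1=O)C2=O | target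

**Totals**
Total step count: 4. Longest linear sequence: 4 (from phloroglucinol).

**Three steps most likely to fail**

Step 3 (the proposed new method). Risks are low enantioselectivity with the small electrophile MeI, O-methylation in the weakly solvating medium, and a second methylation at the other prenylated carbon. Fallback, from 6 back to 8: the known racemic dearomative C-methylation (NaOMe, MeI, MeOH, 0 °C to 23 °C) gives 8 together with its mirror image, the (6R)-dienone F1. Preparative chiral supercritical-fluid chromatography (amylose tris(3,5-dimethylphenylcarbamate) phase, CO2/MeOH with 0.1% formic acid) separates the two, and the (6S) fraction re-enters the route at 8. This replaces catalytic induction by resolution and costs half the material.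

Step 4. Risks are the uncontrolled configuration at C3 (the target epimer is at best about half of the cyclised material), elimination of cation 12 to an alkene instead of hydration, hydride or methyl shifts in 12, and capture of radical 10 by traces of oxygen. Fallback, from 8 back to 13: Mn(OAc)3·2H2O (2 equiv) with Cu(OAc)2·H2O (1 equiv) in degassed AcOH at 23 °C, the known conditions of the racemic series, ends the cascade by copper-mediated elimination without a free cation. This gives the isopropenyl tricycle F2 and its C3 epimer F3 (about 1:1), which are separated by HPLC. Mukaiyama hydration of F2 (Co(acac)2 20 mol%, PhSiH3, O2 1 atm, iPrOH/THF, 23 °C; then PPh3) places the tertiary hydroxyl by hydrogen-atom transfer and gives 13. This is one step longer but uses only precedented operations and still relies on separating the C3 epimers.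

Step 2. Risks are O-prenylation, geminal diprenylation at one carbon and triprenylation, which historically hold the yield of 6 to about 30–40%. Fallback, from 3 back to 6: Friedel–Crafts prenylation of neutral 3 with 2-methylbut-3-en-2-ol (2.2 equiv) and BF3·OEt2 in dioxane at 23 °C. A prenyl cation attacks the free ring carbons of the un-ionised phenol, so the ambident phenoxide and its O- and gem-alkylation pathways are avoided; chroman by-products are removed by chromatography. This detour makes no new compound (F0).

**Further compounds**
F1 | step 3 | (6R)-3,5-dihydroxy-6-methyl-2,6-bis(3-methylbut-2-en-1-yl)-4-(2-methylpropanoyl)cyclohexa-2,4-dien-1-one (enantiomer of 8) | CC(C)C(=O)C1=C(O)[C@@](C)(CC=C(C)C)C(=O)C(CC=C(C)C)=C1O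
F2 | step 4 | (1S,3R,5S,7S)-8-hydroxy-4,4,7-trimethyl-9-(2-methylpropanoyl)-3-(prop-1-en-2-yl)tricyclo[5.3.1.0^1,5]undec-8-ene-10,11-dione (isopropenyl analogue of 13, same spatial arrangement) | CC(C)C(=O)C1=C(O)[C@]2(C)C[C@H]3C(C)(C)[C@@H](C(C)=C)C[C@@]3(C1=O)C2=O
F3 | step 4 | (1S,3S,5S,7S)-8-hydroxy-4,4,7-trimethyl-9-(2-methylpropanoyl)-3-(prop-1-en-2-yl)tricyclo[5.3.1.0^1,5]undec-8-ene-10,11-dione (C3 epimer of F2) | CC(C)C(=O)C1=C(O)[C@]2(C)C[C@H]3C(C)(C)[C@H](C(C)=C)C[C@@]3(C1=O)C2=O
F0 | step 2 | none | none
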